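**Retrosynthetic overview**
- The target comes from its octaacetate by one global deacetylation.
- The octaacetate comes from a single intermolecular endo [4+2] cycloaddition, the same union presumed in the biosynthesis: a peracetylated chalcone (dienophile) adds to a second peracetylated chalcone that carries an (E)-3-methylbutadienyl (dehydroprenyl) diene.
- The dienophile comes from an acid-mediated Claisen–Schmidt condensation of 3,5-diacetoxy-4-prenylacetophenone with 2,4-diacetoxybenzaldehyde; the prenyl group is put on 3,5-dihydroxyacetophenone by direct C-alkylation.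
- The diene comes from Heck dienylation (isoprene) of a 3'-iodochalcone, itself from Claisen–Schmidt condensation of 3-iodo-2,4-dihydroxyacetophenone with the same aldehyde.
- Ring order: all four benzene rings are bought; the cyclohexene is the only ring made, in the penultimate step, and all three stereocentres are set there.

Assumption: the SMILES is taken as written, so the aroyl group on the cyclohexene is 3,5-dihydroxy-4-prenylbenzoyl (no hydroxyl ortho to that ketone), and "kuwanon J" names this structure.

Numbering used for the cyclohexene: C-3'' carries the chalcone-bearing aryl, C-4'' the aroyl group, C-5'' the 2,4-dioxygenated phenyl, and C-1''(CH3)=C-2''.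

**Step 1**
Reactants: 1 2,4-dihydroxybenzaldehyde
Product: 2 2,4-diacetoxybenzaldehyde (4-formyl-1,3-phenylene diacetate)
Conditions: Ac2O, pyridine, 4-(dimethylamino)pyridine (cat.), CH2Cl2, 0 °C to rt
Reagents that add atoms: acetic anhydride, CC(=O)OC(C)=O
Why: DMAP-catalysed O-acetylation (nucleophilic acyl substitution) caps both phenols so that the aldehyde cannot close to a flavylium salt in the later acid-mediated condensations; no stereocentre is formed.

**Step 2**
Reactants: 3 3,5-dihydroxyacetophenone; 4 prenyl bromide (1-bromo-3-methylbut-2-ene)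
Product: 5 1-[3,5-dihydroxy-4-(3-methylbut-2-en-1-yl)phenyl]ethan-1-one
Conditions: 10% KOH (aq), 4 (1.0 equiv), 0 °C to rt
Reagents that add atoms: none
Why: C-alkylation of an ambident phenoxide in water (SN2 prenylation): the dianion reacts at C-4, the only carbon flanked by both oxyanions and not crowded by the acetyl group, by analogy with the standard aqueous 3-C-prenylation of 2,4-dihydroxyacetophenone, with a modest yield (about 30%) accepted for a one-step entry; no stereocentre is formed.

**Step 3**
Reactants: 5 1-[3,5-dihydroxy-4-(3-methylbut-2-en-1-yl)phenyl]ethan-1-one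
Product: 6 5-acetyl-2-(3-methylbut-2-en-1-yl)-1,3-phenylene diacetate
Conditions: Ac2O, pyridine, 4-(dimethylamino)pyridine (cat.), CH2Cl2, rt
Reagents that add atoms: acetic anhydride, CC(=O)OC(C)=O
Why: O-acetylation (nucleophilic acyl substitution) removes the two free phenols ortho to the prenyl group, which would otherwise cyclise to a chroman under the acid of the next step; no stereocentre is formed.

**Step 4**
Reactants: 6 5-acetyl-2-(3-methylbut-2-en-1-yl)-1,3-phenylene diacetate; 2 2,4-diacetoxybenzaldehyde
Product: 8 (E)-1-[3,5-diacetoxy-4-(3-methylbut-2-en-1-yl)phenyl]-3-(2,4-diacetoxyphenyl)prop-2-en-1-one (dienophile), via aldol adduct 7 (not isolated)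
Conditions: BF3·OEt2 (0.5 equiv, promoter), 1,4-dioxane, rt
Reagents that add atoms: none
Why: BF3-mediated Claisen–Schmidt condensation (aldol addition to 7, then dehydration) runs without base, so all four aryl acetates survive, and gives the conjugated E-enone under thermodynamic control; the carbinol centre of 7 is lost on dehydration.

**Step 5**
Reactants: 9 2,4-dihydroxyacetophenone
Product: 10 1-(2,4-dihydroxy-3-iodophenyl)ethan-1-one
Conditions: I2 (0.4 equiv), HIO3 (0.2 equiv), EtOH–H2O, 35 °C
Reagents that add atoms: iodine, [I][I]; iodic acid, O[I](=O)=O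
Why: electrophilic aromatic iodination in which HIO3 reoxidises the iodide formed, so all iodine is used; substitution goes to C-3, the position ortho to both hydroxyl groups; no stereocentre is formed.

**Step 6**
Reactants: 10 1-(2,4-dihydroxy-3-iodophenyl)ethan-1-one; 2 2,4-diacetoxybenzaldehyde
Product: 12 (E)-3-(2,4-diacetoxyphenyl)-1-(2,4-dihydroxy-3-iodophenyl)prop-2-en-1-one, via aldol adduct 11 (not isolated)
Conditions: BF3·OEt2 (0.5 equiv, promoter), 1,4-dioxane, rt; H2O work-up
Reagents that add atoms: none
Why: BF3-mediated Claisen–Schmidt condensation (aldol addition to 11, then dehydration), helped by boron chelation of the 2-hydroxy ketone, gives the E-chalcone without base so the acetates of 2 survive, and any acetyl scrambling is levelled in the next step; no stereocentre remains.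

**Step 7**
Reactants: 12 (E)-3-(2,4-diacetoxyphenyl)-1-(2,4-dihydroxy-3-iodophenyl)prop-2-en-1-one
Product: 13 (E)-1-(2,4-diacetoxy-3-iodophenyl)-3-(2,4-diacetoxyphenyl)prop-2-en-1-one
Conditions: Ac2O, pyridine, 4-(dimethylamino)pyridine (cat.), CH2Cl2, rt to 40 °C
Reagents that add atoms: acetic anhydride, CC(=O)OC(C)=O
Why: exhaustive O-acetylation (DMAP-catalysed acyl transfer) masks the chelating 2'-hydroxyl and the 4'-hydroxyl, which removes the hydrogen-bond activation of this enone and prevents chromene formation from the diene made next; no stereocentre is formed.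

**Step 8**
Reactants: 13 (E)-1-(2,4-diacetoxy-3-iodophenyl)-3-(2,4-diacetoxyphenyl)prop-2-en-1-one; 14 isoprene (2-methylbuta-1,3-diene)
Product: 15 (E)-1-{2,4-diacetoxy-3-[(E)-3-methylbuta-1,3-dien-1-yl]phenyl}-3-(2,4-diacetoxyphenyl)prop-2-en-1-one (diene)
Conditions: Pd(OAc)2 (10 mol%), Ag2CO3 (0.6 equiv), 14 (10 equiv), DMF, 70 °C, sealed tube, BHT (trace)
Reagents that add atoms: none
Why: Mizoroki–Heck arylation of a 1,3-diene: the arylpalladium species adds to the unsubstituted vinyl terminus of isoprene and β-hydride elimination from the π-allyl intermediate gives the conjugated (E)-1-aryl-3-methylbuta-1,3-diene, while Ag2CO3 takes up the iodide without cleaving the acetates; no stereocentre is formed.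

**Step 9**
Reactants: 8 dienophile chalcone tetraacetate; 15 diene chalcone tetraacetate
Product: 16 octa-O-acetate of the target, (3''S,4''R,5''S) (cyclohex-2-ene locants 1S,5S,6R)
Conditions: (3aS)-1-(2-methylphenyl)-3,3-diphenyltetrahydro-1H,3H-pyrrolo[1,2-c][1,3,2]oxazaborole (0.30 equiv) + HN(SO2CF3)2 (0.25 equiv), CH2Cl2, −78 °C; 8 (3 equiv, excess recovered); 15 added over 8 h, −40 to −20 °C
Reagents that add atoms: none
Why: Proposed new method: the cationic boron of the protonated oxazaborolidine binds the carbonyl lone pair of the more electrophilic, unhindered enone of 8 syn to C-α (α-C–H···O contact, s-trans enone), lowers its LUMO and stacks a catalyst phenyl against the α-Re face, so the diene of 15 (largest HOMO coefficient at its CH2 terminus, which bonds to C-β) adds to the open α-Si/β-Si face through the endo transition state and sets C-3'' (S), C-4'' (R) and C-5'' (S) in one event (aroyl cis to the chalcone-bearing aryl, trans to the 2,4-diacetoxyphenyl as carried over from the E-enone), while the threefold excess of 8 and slow addition of 15 suppress self-cycloaddition of 15; the closest known reaction type is the Corey oxazaborolidinium-catalysed enantioselective Diels–Alder reaction of simple α,β-unsaturated ketones and esters, extended here to a chalcone that has no chelating ortho-hydroxyl.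

**Step 10**
Reactants: 16 octa-O-acetate of the target
Product: 17 kuwanon J (target structure as given)
Conditions: K2CO3 (cat.), MeOH (degassed), 0 °C to rt; then NH4Cl (aq)
Reagents that add atoms: none
Why: base-catalysed transesterification (methanolysis) of the eight aryl acetates under conditions mild enough to leave the ketone α-carbon C-4'' and the 2'-hydroxychalcone untouched; no stereocentre is affected.

**Compound list**
1 | 2,4-dihydroxybenzaldehyde | O=Cc1ccc(O)cc1O | starting material
2 | 2,4-diacetoxybenzaldehyde (4-formyl-1,3-phenylene diacetate) | O=Cc1ccc(OC(C)=O)cc1OC(C)=O | intermediate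
3 | 3,5-dihydroxyacetophenone | CC(=O)c1cc(O)cc(O)c1 | starting material
4 | prenyl bromide (1-bromo-3-methylbut-2-ene) | CC(C)=CCBr | starting material
5 | 1-[3,5-dihydroxy-4-(3-methylbut-2-en-1-yl)phenyl]ethan-1-one | CC(=O)c1cc(O)c(CC=C(C)C)c(O)c1 | intermediate
6 | 5-acetyl-2-(3-methylbut-2-en-1-yl)-1,3-phenylene diacetate | CC(=O)c1cc(OC(C)=O)c(CC=C(C)C)c(OC(C)=O)c1 | intermediate
7 | 1-[3,5-diacetoxy-4-(3-methylbut-2-en-1-yl)phenyl]-3-(2,4-diacetoxyphenyl)-3-hydroxypropan-1-one (racemic aldol adduct, not isolated) | CC(C)=CCc1c(OC(C)=O)cc(C(=O)CC(O)c2ccc(OC(C)=O)cc2OC(C)=O)cc1OC(C)=O | intermediate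
8 | (E)-1-[3,5-diacetoxy-4-(3-methylbut-2-en-1-yl)phenyl]-3-(2,4-diacetoxyphenyl)prop-2-en-1-one | CC(C)=CCc1c(OC(C)=O)cc(C(=O)/C=C/c2ccc(OC(C)=O)cc2OC(C)=O)cc1OC(C)=O | intermediate
9 | 2,4-dihydroxyacetophenone | CC(=O)c1ccc(O)cc1O | starting material
10 | 1-(2,4-dihydroxy-3-iodophenyl)ethan-1-one | CC(=O)c1ccc(O)c(I)c1O | intermediate
11 | 3-(2,4-diacetoxyphenyl)-1-(2,4-dihydroxy-3-iodophenyl)-3-hydroxypropan-1-one (racemic aldol adduct, not isolated) | CC(=O)Oc1ccc(C(O)CC(=O)c2ccc(O)c(I)c2O)c(OC(C)=O)c1 | intermediate
12 | (E)-3-(2,4-diacetoxyphenyl)-1-(2,4-dihydroxy-3-iodophenyl)prop-2-en-1-one | CC(=O)Oc1ccc(/C=C/C(=O)c2ccc(O)c(I)c2O)c(OC(C)=O)c1 | intermediate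
13 | (E)-1-(2,4-diacetoxy-3-iodophenyl)-3-(2,4-diacetoxyphenyl)prop-2-en-1-one | CC(=O)Oc1ccc(/C=C/C(=O)c2ccc(OC(C)=O)c(I)c2OC(C)=O)c(OC(C)=O)c1 | intermediate
14 | isoprene (2-methylbuta-1,3-diene) | C=CC(C)=C | starting material
15 | (E)-1-{2,4-diacetoxy-3-[(E)-3-methylbuta-1,3-dien-1-yl]phenyl}-3-(2,4-diacetoxyphenyl)prop-2-en-1-one | CC(=O)Oc1ccc(/C=C/C(=O)c2ccc(OC(C)=O)c(/C=C/C(C)=C)c2OC(C)=O)c(OC(C)=O)c1 | intermediate
16 | octa-O-acetate of the target, (3''S,4''R,5''S) | CC(C)=CCc1c(OC(C)=O)cc(C(=O)[C@H]2[C@@H](c3c(OC(C)=O)ccc(C(=O)/C=C/c4ccc(OC(C)=O)cc4OC(C)=O)c3OC(C)=O)C=C(C)C[C@@H]2c2ccc(OC(C)=O)cc2OC(C)=O)cc1OC(C)=O | intermediate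
17 | kuwanon J as given, (3''S,4''R,5''S) | CC(C)=CCc1c(O)cc(C(=O)[C@H]2[C@@H](c3c(O)ccc(C(=O)/C=C/c4ccc(O)cc4O)c3O)C=C(C)C[C@@H]2c2ccc(O)cc2O)cc1O | target

**Step count**
Total: 10 steps. Longest linear sequence: 6 steps (steps 5, 6, 7, 8, 9, 10; the branch through steps 1, 6, 7, 8, 9, 10 is equally long).

**Three steps most likely to fail**

Step 9 is the main risk. The unchelated chalcone 8 may react too slowly, or with low endo and enantioselectivity, under the oxazaborolidinium salt. The facial sense rests on a binding model; if the first run gives the antipode, the (3aR) catalyst replaces the (3aS) one. Diene 15 can also act as its own dienophile. The fallback sets out from 8 and 15: they are combined without catalyst in CH2Cl2 at about 10 kbar and room temperature (or in toluene at 110 °C with BHT). This gives the endo adduct as a racemate, that is 16 together with its enantiomer, the (3''R,4''S,5''R)-octaacetate F1. The endo racemate is separated from exo material on silica and resolved by preparative HPLC on a chiral stationary phase. The route is rejoined at 16 and continues with step 10.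

Step 2 may give a low yield or a mixture of C-4, C-2 and O-prenylated products. The fallback sets out from 3. MOMCl with iPr2NEt gives 1-[3,5-bis(methoxymethoxy)phenyl]ethan-1-one F2, and NaBH4 in MeOH gives 1-[3,5-bis(methoxymethoxy)phenyl]ethan-1-ol F3. n-BuLi (2.3 equiv, THF, 0 °C) then lithiates the position between the two MOM ethers (directed ortho-metalation); after CuBr·SMe2, prenyl bromide 4 gives 1-[3,5-bis(methoxymethoxy)-4-(3-methylbut-2-en-1-yl)phenyl]ethan-1-ol F4. MnO2 in CH2Cl2 returns the ketone 1-[3,5-bis(methoxymethoxy)-4-(3-methylbut-2-en-1-yl)phenyl]ethan-1-one F5. Brief treatment with dilute HCl in MeOH at room temperature removes the MOM groups, and the route is rejoined at 5.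

Step 8 may suffer from slow insertion at the di-ortho-substituted aryl iodide, from the regioisomeric 2-methyl diene, or from oligomerisation of isoprene. The fallback sets out from 13. A Heck reaction with 2-methylbut-3-en-2-ol (C=CC(C)(C)O) under Pd(OAc)2 and Ag2CO3 in DMF at 70 °C gives the tertiary allylic alcohol (E)-1-{2,4-diacetoxy-3-[(E)-3-hydroxy-3-methylbut-1-en-1-yl]phenyl}-3-(2,4-diacetoxyphenyl)prop-2-en-1-one F6. Dehydration with catalytic pyridinium p-toluenesulfonate in toluene at 80 °C then gives 15, where the route is rejoined; no chromene can form because both ortho oxygens are acetylated.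

**Further compounds**
F1 | step 9 | enantiomer of 16, (3''R,4''S,5''R)-octaacetate | CC(C)=CCc1c(OC(C)=O)cc(C(=O)[C@@H]2[C@H](c3c(OC(C)=O)ccc(C(=O)/C=C/c4ccc(OC(C)=O)cc4OC(C)=O)c3OC(C)=O)C=C(C)C[C@H]2c2ccc(OC(C)=O)cc2OC(C)=O)cc1OC(C)=O
F2 | step 2 | 1-[3,5-bis(methoxymethoxy)phenyl]ethan-1-one | COCOc1cc(OCOC)cc(C(C)=O)c1
F3 | step 2 | 1-[3,5-bis(methoxymethoxy)phenyl]ethan-1-ol (racemic) | COCOc1cc(OCOC)cc(C(C)O)c1
F4 | step 2 | 1-[3,5-bis(methoxymethoxy)-4-(3-methylbut-2-en-1-yl)phenyl]ethan-1-ol (racemic) | COCOc1cc(C(C)O)cc(OCOC)c1CC=C(C)C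
F5 | step 2 | 1-[3,5-bis(methoxymethoxy)-4-(3-methylbut-2-en-1-yl)phenyl]ethan-1-one | COCOc1cc(C(C)=O)cc(OCOC)c1CC=C(C)C
F6 | step 8 | (E)-1-{2,4-diacetoxy-3-[(E)-3-hydroxy-3-methylbut-1-en-1-yl]phenyl}-3-(2,4-diacetoxyphenyl)prop-2-en-1-one | CC(=O)Oc1ccc(/C=C/C(=O)c2ccc(OC(C)=O)c(/C=C/C(C)(C)O)c2OC(C)=O)c(OC(C)=O)c1
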